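## The problem

Umbilicaric acid (16) is a linear tridepside: three C8 benzoic acid units joined by two aryl ester bonds, each running from the C4 oxygen of one ring to the carboxyl carbon of the next. Ring positions are numbered from the carboxyl-bearing carbon (C1), with the methyl group at C6.

- There are no stereocentres, so the difficulties are regiochemical and chemoselective.
- Ring A carries OCH3 at C2 and a free OH at C4. This is the reverse of what direct methylation of an orsellinate gives, because the unchelated C4 hydroxyl reacts first.
- The two depside links are activated aryl esters. They do not tolerate hydroxide, alkoxide, amines in excess or hydride, and they can migrate between phenols.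
- The terminal ring C acid is a β-resorcylic acid that decarboxylates on heating, and the free resorcinol rings are easily oxidised.
- Classical syntheses carry the C2 hydroxyls of rings B and C through the whole sequence as benzyl ethers, which is where most of the steps go.
- The feature that allows a shortcut: on rings B and C the C2 hydroxyl lies ortho to the C1 ester carbonyl, and the other ortho position (C6) holds CH3. A carbonyl-bound metal can therefore reach only one C-H bond on each ring. Ring A has OCH3 and CH3 at both ortho positions and offers none.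

## Retrosynthesis

**16 to 15.** The last disconnection removes the two protecting groups: a 2,2,2-trichloroethyl ester on the ring C carboxyl and a 2,2,2-trichloroethyl carbonate on the ring A C4 oxygen. Both leave in one zinc reduction at room temperature, with no base or nucleophile near the depside links. A benzyl ester and an acetate were the obvious alternatives. The benzyl group has an acid-labile C-O bond and oxidisable benzylic C-H bonds, which is a liability in hot trifluoroacetic acid with persulfate. The acetate would later have to be cleaved by a nucleophile next to three other aryl esters. The trichloroethyl groups have neither weakness.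

**15 to 13.** The two C2-O bonds of rings B and C are cut together, leaving C-H bonds in 13. This is preferred over disconnecting an ester first because it removes both salicylate hydroxyls from the whole preceding sequence. No hydroxyl protection is needed on rings B and C, and both rings derive from 4-hydroxy-2-methylbenzoic acid (6). The forward reaction has to oxidise exactly one C-H bond on each of two rings, leave ring A alone, and spare two depside links, an aryl carbonate and a trichloroethyl ester.

**13 to 5 and 11.** The A-B ester bond is cut next. The hindered 2,6-disubstituted ring A acid 5 is the only fragment that needs several steps, so it is joined last. Its steric crowding favours acylation through an acylium-type mixed anhydride with trifluoroacetic anhydride, the standard way to make depsides from such acids. The partner 11 is a didepside with a single free phenol.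

**11 to 9 and 7 (via 10).** The B-C ester bond is cut into two derivatives of the same acid 6: the trichloroethyl ester 7 as phenol component and the silyl-protected acid 9 as acyl component. The silyl ether on ring B prevents self-condensation of the hydroxy acid. It is removed under buffered fluoride, conditions to which the trichloroethyl ester is inert.

**5 to 1 (via 4, 3 and 2).** The ring A acid is traced to orsellinic acid (1). The chelated C2 hydroxyl of 1 is unreactive, so benzylation caps the carboxyl group and the C4 oxygen first (2). Methylation then goes to C2 (3), and hydrogenolysis frees both benzyl-protected sites at once (4). The carbonate is put on last (5), after the hydrogenation, so that no C-Cl bond is exposed to palladium and hydrogen.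

## Roads not taken

**Alternative 1:** Ring B would be built by a Danheiser benzannulation instead of being bought.

- Cut: the bonds C2-C3, C4-C5 and C1-C2 of ring B.
- Forward step: irradiation of the diazoketone 4-[(benzyloxy)carbonyl]-3-(benzyloxy)-5-methylphenyl (E)-5-diazo-3-methyl-4-oxopent-2-enoate A1 triggers a Wolff rearrangement to a vinylketene. This adds to (triisopropylsilyloxy)ethyne A2 in a [2+2] sense. The cyclobutenone opens and the dienylketene closes by 6π electrocyclisation to the didepside benzyl 2-(benzyloxy)-4-({2-hydroxy-6-methyl-4-[(triisopropylsilyl)oxy]benzoyl}oxy)-6-methylbenzoate A3.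
- Merits: the ring B oxygens emerge cleanly differentiated (free C2 hydroxyl, silylated C4 hydroxyl), and no oxidant ever meets the depside links. In that respect it is safer than the chosen plan.
- Weak points: A1 is a diazoketone that also contains an aryl acrylate, and it takes several steps to make. Aryl esters can undergo photo-Fries rearrangement under the irradiation. Ring C still has to be brought in as a protected orsellinate, ring A still needs the same preparation, and the silyl group must be removed by fluoride next to an aryl ester.
- Comparison: a whole ring is constructed that the chosen plan obtains from a commodity acid. The chosen plan sets its short sequence and absence of hydroxyl protection on rings B and C against the cleaner oxidation-state handling of this road.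

**Alternative 2:** Ring B would be closed biomimetically.

- Cut: the C1-C6 bond of ring B.
- Forward step: the tetraketide ester 4-[(benzyloxy)carbonyl]-3-hydroxy-5-methylphenyl 3,5,7-trioxooctanoate A4 undergoes intramolecular aldol addition of C2 to the C7 ketone, then dehydration and enolisation, to give benzyl 4-[(2,4-dihydroxy-6-methylbenzoyl)oxy]-2-hydroxy-6-methylbenzoate A5.
- Merits: A5 has both ring B hydroxyls free. The chelated C2 hydroxyl is inert, so ring A could be attached at C4 without any protection. This is at least as economical in protecting groups as the chosen plan, and it follows the biosynthesis.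
- Weak points: A4 is an aryl ester of a polycarbonyl acid with an aryloxide as a good leaving group. Under the base needed for the aldol, Claisen-type C-acylation and lactonisation with expulsion of the ring C phenol compete directly with ring closure. Acylating a phenol with a triketo acid equivalent to make A4 is itself poorly controlled.
- Comparison: the chosen plan has to prove a twofold C-H oxidation, but its substrate 13 is a stable, fully characterisable compound assembled by standard esterifications.

**Alternative 3:** Ring B would come from a 2-pyrone.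

- Cut: the bonds C5-C6 and C3-C4 of ring B.
- Forward step: the pyrone ester 4-[(benzyloxy)carbonyl]-3-hydroxy-5-methylphenyl 4-(benzyloxy)-6-methyl-2-oxo-2H-pyran-5-carboxylate A6 reacts with 1,1-bis(trimethylsilyloxy)ethene A7 in a Diels-Alder reaction. Loss of CO2 and silanol from the bicyclic adduct gives benzyl 4-{[2-(benzyloxy)-4-hydroxy-6-methylbenzoyl]oxy}-2-hydroxy-6-methylbenzoate A8.
- Merits: the regiochemistry is fixed by the polarity of the two partners. A8 has exactly the pattern needed for the next acylation (C4 hydroxyl free, C2 oxygen protected), which is better than anything the chosen plan offers at the corresponding stage.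
- Weak points: a 4-alkoxy-2-pyrone is an electron-rich, sluggish diene for an electron-rich dienophile. A7 can instead transfer silicon to the free ring C phenol or attack the aryl ester. The pyrone acid needs its own multistep synthesis, and rings A and C still come from orsellinate chemistry with their own protecting groups.
- Comparison: the chosen plan uses two cheap aromatic acids and installs both hydroxyls in one operation. Its weakness, that the fully assembled tridepside is exposed to an acidic oxidising medium, is one this road does not have.

Key step: step 10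

## Route

Remark on the chemistry: the two aryl trifluoroacetates formed in the key step are assumed to hydrolyse completely during aqueous work-up, so 14 is not isolated.

Step 1
Reactants: 1 orsellinic acid (2,4-dihydroxy-6-methylbenzoic acid)
Product: 2 benzyl 4-(benzyloxy)-2-hydroxy-6-methylbenzoate
Conditions: BnBr (2.1 equiv), K2CO3, DMF, 0 °C to rt
Reagents that add atoms: benzyl bromide, BrCc1ccccc1
Why: Williamson-type O-alkylation of the carboxylate and of the unchelated C4 phenoxide; the C2 hydroxyl is hydrogen-bonded to the carbonyl and should stay free with two equivalents of halide, and the low temperature keeps the acid from decarboxylating before it is esterified.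

Step 2
Reactants: 2 benzyl 4-(benzyloxy)-2-hydroxy-6-methylbenzoate
Product: 3 benzyl 4-(benzyloxy)-2-methoxy-6-methylbenzoate
Conditions: MeI, K2CO3, DMF, 50 °C
Reagents that add atoms: iodomethane, CI
Why: Williamson methylation of the chelated phenol, which reacts on gentle heating once the more reactive oxygen atoms are blocked; the hindered benzyl ester is stable to carbonate.

Step 3
Reactants: 3 benzyl 4-(benzyloxy)-2-methoxy-6-methylbenzoate
Product: 4 4-hydroxy-2-methoxy-6-methylbenzoic acid
Conditions: H2 (1 atm), 10% Pd/C, EtOAc/MeOH, rt
Reagents that add atoms: none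
Why: Catalytic hydrogenolysis cleaves the benzyl ester and the benzyl ether in one operation and leaves the methyl ether and the arene untouched.

Step 4
Reactants: 4 4-hydroxy-2-methoxy-6-methylbenzoic acid
Product: 5 2-methoxy-6-methyl-4-{[(2,2,2-trichloroethoxy)carbonyl]oxy}benzoic acid
Conditions: ClCO2CH2CCl3 (1.05 equiv), NaOH (2 equiv), H2O/THF, 0 °C; then dilute HCl
Reagents that add atoms: 2,2,2-trichloroethyl chloroformate, ClC(=O)OCC(Cl)(Cl)Cl
Why: Schotten-Baumann acylation of the dianion, in which the phenoxide is far more nucleophilic than the hindered 2,6-disubstituted carboxylate; this is the classical chloroformate protection of phenolic acids, and any mixed carbonic anhydride is hydrolysed back to the acid in the aqueous medium.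

Step 5
Reactants: 6 4-hydroxy-2-methylbenzoic acid
Product: 7 2,2,2-trichloroethyl 4-hydroxy-2-methylbenzoate
Conditions: Cl3CCH2OH (5 equiv), TsOH·H2O (cat.), toluene, reflux, Dean-Stark trap
Reagents that add atoms: 2,2,2-trichloroethanol, OCC(Cl)(Cl)Cl
Why: Fischer esterification driven by azeotropic removal of water; under acid catalysis the phenol does not compete with the alcohol, so no hydroxyl protection is needed.

Step 6
Reactants: 6 4-hydroxy-2-methylbenzoic acid
Product: 9 4-[(tert-butyldimethylsilyl)oxy]-2-methylbenzoic acid, via bis-silylated acid 8 (not isolated)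
Conditions: TBSCl (2.3 equiv), imidazole, DMF, rt; then AcOH/THF/H2O, rt
Reagents that add atoms: tert-butyldimethylsilyl chloride, CC(C)(C)[Si](C)(C)Cl
Why: Exhaustive silylation followed by selective hydrolysis of the much more labile silyl ester, the standard way to an O-silylated hydroxy acid; the aryl silyl ether is stable to aqueous acetic acid at room temperature.

Step 7
Reactants: 9 4-[(tert-butyldimethylsilyl)oxy]-2-methylbenzoic acid; 7 2,2,2-trichloroethyl 4-hydroxy-2-methylbenzoate
Product: 10 2,2,2-trichloroethyl 4-({4-[(tert-butyldimethylsilyl)oxy]-2-methylbenzoyl}oxy)-2-methylbenzoate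
Conditions: DCC, DMAP (cat.), CH2Cl2, 0 °C to rt
Reagents that add atoms: none
Why: Steglich esterification of a mono-ortho-substituted benzoic acid with a phenol; the acylpyridinium intermediate acylates the weakly nucleophilic para-acyl phenol, and neither the silyl ether nor the trichloroethyl ester is affected.

Step 8
Reactants: 10 2,2,2-trichloroethyl 4-({4-[(tert-butyldimethylsilyl)oxy]-2-methylbenzoyl}oxy)-2-methylbenzoate
Product: 11 2,2,2-trichloroethyl 4-[(4-hydroxy-2-methylbenzoyl)oxy]-2-methylbenzoate
Conditions: Bu4NF, AcOH (1:1), THF, 0 °C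
Reagents that add atoms: none
Why: Fluoride-induced cleavage of an aryl silyl ether; buffering with acetic acid protonates the phenoxide as it forms, so it cannot attack the aryl ester or the trichloroethyl ester.

Step 9
Reactants: 5 2-methoxy-6-methyl-4-{[(2,2,2-trichloroethoxy)carbonyl]oxy}benzoic acid; 11 2,2,2-trichloroethyl 4-[(4-hydroxy-2-methylbenzoyl)oxy]-2-methylbenzoate
Product: 13 2,2,2-trichloroethyl 4-{[4-({2-methoxy-6-methyl-4-[(2,2,2-trichloroethoxy)carbonyloxy]benzoyl}oxy)-2-methylbenzoyl]oxy}-2-methylbenzoate, via mixed anhydride 12 (not isolated)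
Conditions: (CF3CO)2O, toluene, rt
Reagents that add atoms: none
Why: Depside formation through the mixed trifluoroacetic anhydride; the two ortho substituents of ring A favour ionisation to an acylium-type species that is captured by the phenol, the established method for hindered 2,6-disubstituted benzoic acids, and the acidic medium leaves carbonate and esters intact.

Step 10
Reactants: 13 2,2,2-trichloroethyl 4-{[4-({2-methoxy-6-methyl-4-[(2,2,2-trichloroethoxy)carbonyloxy]benzoyl}oxy)-2-methylbenzoyl]oxy}-2-methylbenzoate
Product: 15 2,2,2-trichloroethyl 2-hydroxy-4-{[2-hydroxy-4-({2-methoxy-6-methyl-4-[(2,2,2-trichloroethoxy)carbonyloxy]benzoyl}oxy)-6-methylbenzoyl]oxy}-6-methylbenzoate, via bis(trifluoroacetate) 14 (not isolated)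
Conditions: [RuCl2(p-cymene)]2 (5 mol %), K2S2O8 (4 equiv), CF3CO2H/(CF3CO)2O, 80 °C; then H2O/THF, rt
Reagents that add atoms: trifluoroacetic acid, OC(=O)C(F)(F)F
Why: The C1 ester carbonyl of ring B and that of ring C each bind a cationic divalent ruthenium trifluoroacetate, and carboxylate-assisted metalation cleaves the one ortho C2-H bond to give a five-membered ruthenacycle. K2S2O8 oxidises this to a tetravalent ruthenium aryl trifluoroacetate, C-O reductive elimination releases the aryl trifluoroacetate and returns divalent ruthenium, and the cycle runs once on each ring to give 14, which is hydrolysed to 15 on work-up. The closest known reaction type is the ruthenium-catalysed ester-directed ortho C-H hydroxylation of alkyl benzoates with persulfate in trifluoroacetic acid and its anhydride; here it is asked to work with a trichloroethyl benzoate and an aryl benzoate, which are weaker carbonyl donors. No ring is closed and no stereocentre is formed. The selectivity needed is site selectivity, and the substrate secures it: on rings B and C the second ortho position C6 carries CH3, so C2-H is the only bond that can give the five-membered chelate, and six-membered chelation through an acyloxy carbonyl toward C3 is disfavoured by ring size. Ring A has no C-H bond ortho to its carbonyl, its two C-H bonds are each flanked by two substituents, and the electron-withdrawing carbonate lowers its tendency to non-directed oxidation. The new phenols exist as trifluoroacetates in the medium, which shields them from over-oxidation, and the trichloroethyl groups have no acid-labile or easily oxidised position.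

Step 11
Reactants: 15 2,2,2-trichloroethyl 2-hydroxy-4-{[2-hydroxy-4-({2-methoxy-6-methyl-4-[(2,2,2-trichloroethoxy)carbonyloxy]benzoyl}oxy)-6-methylbenzoyl]oxy}-6-methylbenzoate
Product: 16 umbilicaric acid (2-hydroxy-4-{[2-hydroxy-4-[(4-hydroxy-2-methoxy-6-methylbenzoyl)oxy]-6-methylbenzoyl]oxy}-6-methylbenzoic acid)
Conditions: Zn dust, AcOH/THF, rt
Reagents that add atoms: none
Why: Reductive β-elimination of both 2,2,2-trichloroethyl groups by electron transfer from zinc frees the carboxylic acid directly and the ring A phenol after loss of CO2; aryl esters are inert to zinc in acetic acid, so the depside links survive.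

## Compound list

1 | orsellinic acid (2,4-dihydroxy-6-methylbenzoic acid) | Cc1cc(O)cc(O)c1C(=O)O | starting material
2 | benzyl 4-(benzyloxy)-2-hydroxy-6-methylbenzoate | Cc1cc(OCc2ccccc2)cc(O)c1C(=O)OCc1ccccc1 | intermediate
3 | benzyl 4-(benzyloxy)-2-methoxy-6-methylbenzoate | COc1cc(OCc2ccccc2)cc(C)c1C(=O)OCc1ccccc1 | intermediate
4 | 4-hydroxy-2-methoxy-6-methylbenzoic acid | COc1cc(O)cc(C)c1C(=O)O | intermediate
5 | 2-methoxy-6-methyl-4-{[(2,2,2-trichloroethoxy)carbonyl]oxy}benzoic acid | COc1cc(OC(=O)OCC(Cl)(Cl)Cl)cc(C)c1C(=O)O | intermediate
6 | 4-hydroxy-2-methylbenzoic acid | Cc1cc(O)ccc1C(=O)O | starting material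
7 | 2,2,2-trichloroethyl 4-hydroxy-2-methylbenzoate | Cc1cc(O)ccc1C(=O)OCC(Cl)(Cl)Cl | intermediate
8 | tert-butyldimethylsilyl 4-[(tert-butyldimethylsilyl)oxy]-2-methylbenzoate | Cc1cc(O[Si](C)(C)C(C)(C)C)ccc1C(=O)O[Si](C)(C)C(C)(C)C | intermediate (not isolated)
9 | 4-[(tert-butyldimethylsilyl)oxy]-2-methylbenzoic acid | Cc1cc(O[Si](C)(C)C(C)(C)C)ccc1C(=O)O | intermediate
10 | 2,2,2-trichloroethyl 4-({4-[(tert-butyldimethylsilyl)oxy]-2-methylbenzoyl}oxy)-2-methylbenzoate | Cc1cc(O[Si](C)(C)C(C)(C)C)ccc1C(=O)Oc1cc(C)c(C(=O)OCC(Cl)(Cl)Cl)cc1 | intermediate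
11 | 2,2,2-trichloroethyl 4-[(4-hydroxy-2-methylbenzoyl)oxy]-2-methylbenzoate | Cc1cc(O)ccc1C(=O)Oc1cc(C)c(C(=O)OCC(Cl)(Cl)Cl)cc1 | intermediate
12 | 2-methoxy-6-methyl-4-{[(2,2,2-trichloroethoxy)carbonyl]oxy}benzoic trifluoroacetic anhydride | COc1cc(OC(=O)OCC(Cl)(Cl)Cl)cc(C)c1C(=O)OC(=O)C(F)(F)F | intermediate (not isolated)
13 | 2,2,2-trichloroethyl 4-{[4-({2-methoxy-6-methyl-4-[(2,2,2-trichloroethoxy)carbonyloxy]benzoyl}oxy)-2-methylbenzoyl]oxy}-2-methylbenzoate | COc1cc(OC(=O)OCC(Cl)(Cl)Cl)cc(C)c1C(=O)Oc1cc(C)c(C(=O)Oc2cc(C)c(C(=O)OCC(Cl)(Cl)Cl)cc2)cc1 | intermediate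
14 | 2,2,2-trichloroethyl 4-{[4-({2-methoxy-6-methyl-4-[(2,2,2-trichloroethoxy)carbonyloxy]benzoyl}oxy)-2-methyl-6-(trifluoroacetoxy)benzoyl]oxy}-2-methyl-6-(trifluoroacetoxy)benzoate | COc1cc(OC(=O)OCC(Cl)(Cl)Cl)cc(C)c1C(=O)Oc1cc(C)c(C(=O)Oc2cc(C)c(C(=O)OCC(Cl)(Cl)Cl)c(OC(=O)C(F)(F)F)c2)c(OC(=O)C(F)(F)F)c1 | intermediate (not isolated)
15 | 2,2,2-trichloroethyl 2-hydroxy-4-{[2-hydroxy-4-({2-methoxy-6-methyl-4-[(2,2,2-trichloroethoxy)carbonyloxy]benzoyl}oxy)-6-methylbenzoyl]oxy}-6-methylbenzoate | COc1cc(OC(=O)OCC(Cl)(Cl)Cl)cc(C)c1C(=O)Oc1cc(C)c(C(=O)Oc2cc(C)c(C(=O)OCC(Cl)(Cl)Cl)c(O)c2)c(O)c1 | intermediate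
16 | umbilicaric acid | COc1cc(O)cc(C)c1C(=O)Oc1cc(C)c(C(=O)Oc2cc(C)c(C(=O)O)c(O)c2)c(O)c1 | target

## Step count and risks

Total step count: 11. Longest linear sequence: 7 steps (steps 1, 2, 3, 4, 9, 10, 11).

**Step 10 (key step).** Three processes may interfere.

- The trichloroethyl ester and the aryl ester are weaker carbonyl donors than the alkyl benzoates on which this hydroxylation is established. Metalation may be slow and the reaction may stall after oxygenation of one ring.
- In hot trifluoroacetic acid with its anhydride, the 2,6-disubstituted ring A ester can ionise toward an acylium species, leading to acidolysis or scrambling of the depside links.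
- Non-directed electrophilic oxidation of ring A para to the methoxyl group, or six-membered chelation toward C3 of ring B or C, may erode site selectivity.

Fallback: abandon late-stage oxidation and carry the hydroxyls in from the start, with benzyl protection throughout. It sets out from 3 and comes back to the route at 16.

- Saponification of 3 (KOH, aqueous DMSO, heat) should give 4-(benzyloxy)-2-methoxy-6-methylbenzoic acid F1.
- Esterification of F1 with commercial 2,4-dihydroxy-6-methylbenzaldehyde, using trifluoroacetic anhydride in toluene, should acylate only the unchelated C4 hydroxyl and give 4-formyl-3-hydroxy-5-methylphenyl 4-(benzyloxy)-2-methoxy-6-methylbenzoate F2.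
- Benzylation (BnBr, K2CO3, acetone) should give 3-(benzyloxy)-4-formyl-5-methylphenyl 4-(benzyloxy)-2-methoxy-6-methylbenzoate F3.
- Pinnick oxidation (NaClO2, NaH2PO4, 2-methyl-2-butene, t-BuOH/H2O) should give 2-(benzyloxy)-4-{[4-(benzyloxy)-2-methoxy-6-methylbenzoyl]oxy}-6-methylbenzoic acid F4.
- Separately, 1 would be converted with BnBr and KHCO3 in DMF into benzyl 2,4-dihydroxy-6-methylbenzoate F5.
- Coupling of F4 with F5 by trifluoroacetic anhydride in toluene should give benzyl 4-{[2-(benzyloxy)-4-{[4-(benzyloxy)-2-methoxy-6-methylbenzoyl]oxy}-6-methylbenzoyl]oxy}-2-hydroxy-6-methylbenzoate F6.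
- Hydrogenolysis of F6 (H2, Pd/C, EtOAc) should give 16.

**Step 4.** The chloroformate may acylate the carboxylate as well as the phenoxide, or be hydrolysed, and the aryl carbonate may be cleaved if the alkali is in excess. Fallback, from 4 back to 5: acylate exhaustively with two equivalents of the chloroformate and pyridine in CH2Cl2 to give 2-methoxy-6-methyl-4-{[(2,2,2-trichloroethoxy)carbonyl]oxy}benzoic 2,2,2-trichloroethyl carbonic anhydride F7. Then hydrolyse only the mixed anhydride with aqueous NaHCO3 in THF. Water attacks the unhindered carbonate carbonyl of the anhydride and regenerates the hindered acid, giving 5.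

**Step 8.** Fluoride or the liberated phenoxide may trigger transesterification or cleavage of the activated aryl ester, or attack the trichloroethyl ester. Fallback: avoid a phenol protecting group on ring B by masking its acid as an aldehyde and reversing the order of assembly. It sets out from 5 and rejoins the route at 13.

- 5 would be coupled with commercial 4-hydroxy-2-methylbenzaldehyde (trifluoroacetic anhydride, toluene) to give 4-formyl-3-methylphenyl 2-methoxy-6-methyl-4-{[(2,2,2-trichloroethoxy)carbonyl]oxy}benzoate F8.
- Pinnick oxidation should give 4-[(2-methoxy-6-methyl-4-{[(2,2,2-trichloroethoxy)carbonyl]oxy}benzoyl)oxy]-2-methylbenzoic acid F9.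
- Oxalyl chloride with catalytic DMF should give 4-(chlorocarbonyl)-3-methylphenyl 2-methoxy-6-methyl-4-{[(2,2,2-trichloroethoxy)carbonyl]oxy}benzoate F10.
- F10 would acylate 7 in CH2Cl2 with pyridine to give 13.

**Step 9.** The carbonate makes ring A less electron-rich than the alkoxy acids usually used, so acylium formation may be slow, and trifluoroacetylation of phenol 11 or transfer of the carbonate group may take over. Fallback, from 5 back to 13: replace acid-mediated acylium chemistry by base-mediated addition-elimination. 5 would be converted with oxalyl chloride and catalytic DMF into 2-methoxy-6-methyl-4-{[(2,2,2-trichloroethoxy)carbonyl]oxy}benzoyl chloride F11. The isolated chloride would be used to acylate 11 in CH2Cl2 with pyridine at 0 °C, giving 13.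

## Further compounds

F1 | step 10 | 4-(benzyloxy)-2-methoxy-6-methylbenzoic acid | COc1cc(OCc2ccccc2)cc(C)c1C(=O)O
F2 | step 10 | 4-formyl-3-hydroxy-5-methylphenyl 4-(benzyloxy)-2-methoxy-6-methylbenzoate | COc1cc(OCc2ccccc2)cc(C)c1C(=O)Oc1cc(C)c(C=O)c(O)c1
F3 | step 10 | 3-(benzyloxy)-4-formyl-5-methylphenyl 4-(benzyloxy)-2-methoxy-6-methylbenzoate | COc1cc(OCc2ccccc2)cc(C)c1C(=O)Oc1cc(C)c(C=O)c(OCc2ccccc2)c1
F4 | step 10 | 2-(benzyloxy)-4-{[4-(benzyloxy)-2-methoxy-6-methylbenzoyl]oxy}-6-methylbenzoic acid | COc1cc(OCc2ccccc2)cc(C)c1C(=O)Oc1cc(C)c(C(=O)O)c(OCc2ccccc2)c1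
F5 | step 10 | benzyl 2,4-dihydroxy-6-methylbenzoate | Cc1cc(O)cc(O)c1C(=O)OCc1ccccc1
F6 | step 10 | benzyl 4-{[2-(benzyloxy)-4-{[4-(benzyloxy)-2-methoxy-6-methylbenzoyl]oxy}-6-methylbenzoyl]oxy}-2-hydroxy-6-methylbenzoate | COc1cc(OCc2ccccc2)cc(C)c1C(=O)Oc1cc(C)c(C(=O)Oc2cc(C)c(C(=O)OCc3ccccc3)c(O)c2)c(OCc2ccccc2)c1
F7 | step 4 | 2-methoxy-6-methyl-4-{[(2,2,2-trichloroethoxy)carbonyl]oxy}benzoic 2,2,2-trichloroethyl carbonic anhydride | COc1cc(OC(=O)OCC(Cl)(Cl)Cl)cc(C)c1C(=O)OC(=O)OCC(Cl)(Cl)Cl
F8 | step 8 | 4-formyl-3-methylphenyl 2-methoxy-6-methyl-4-{[(2,2,2-trichloroethoxy)carbonyl]oxy}benzoate | COc1cc(OC(=O)OCC(Cl)(Cl)Cl)cc(C)c1C(=O)Oc1cc(C)c(C=O)cc1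
F9 | step 8 | 4-[(2-methoxy-6-methyl-4-{[(2,2,2-trichloroethoxy)carbonyl]oxy}benzoyl)oxy]-2-methylbenzoic acid | COc1cc(OC(=O)OCC(Cl)(Cl)Cl)cc(C)c1C(=O)Oc1cc(C)c(C(=O)O)cc1
F10 | step 8 | 4-(chlorocarbonyl)-3-methylphenyl 2-methoxy-6-methyl-4-{[(2,2,2-trichloroethoxy)carbonyl]oxy}benzoate | COc1cc(OC(=O)OCC(Cl)(Cl)Cl)cc(C)c1C(=O)Oc1cc(C)c(C(=O)Cl)cc1
F11 | step 9 | 2-methoxy-6-methyl-4-{[(2,2,2-trichloroethoxy)carbonyl]oxy}benzoyl chloride | COc1cc(OC(=O)OCC(Cl)(Cl)Cl)cc(C)c1C(=O)Cl
A1 | alternative 1 | 4-[(benzyloxy)carbonyl]-3-(benzyloxy)-5-methylphenyl (E)-5-diazo-3-methyl-4-oxopent-2-enoate | [N-]=[N+]=CC(=O)/C(C)=C/C(=O)Oc1cc(C)c(C(=O)OCc2ccccc2)c(OCc2ccccc2)c1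
A2 | alternative 1 | (triisopropylsilyloxy)ethyne | C#CO[Si](C(C)C)(C(C)C)C(C)C
A3 | alternative 1 | benzyl 2-(benzyloxy)-4-({2-hydroxy-6-methyl-4-[(triisopropylsilyl)oxy]benzoyl}oxy)-6-methylbenzoate | Cc1cc(O[Si](C(C)C)(C(C)C)C(C)C)cc(O)c1C(=O)Oc1cc(C)c(C(=O)OCc2ccccc2)c(OCc2ccccc2)c1
A4 | alternative 2 | 4-[(benzyloxy)carbonyl]-3-hydroxy-5-methylphenyl 3,5,7-trioxooctanoate | CC(=O)CC(=O)CC(=O)CC(=O)Oc1cc(C)c(C(=O)OCc2ccccc2)c(O)c1
A5 | alternative 2 | benzyl 4-[(2,4-dihydroxy-6-methylbenzoyl)oxy]-2-hydroxy-6-methylbenzoate | Cc1cc(O)cc(O)c1C(=O)Oc1cc(C)c(C(=O)OCc2ccccc2)c(O)c1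
A6 | alternative 3 | 4-[(benzyloxy)carbonyl]-3-hydroxy-5-methylphenyl 4-(benzyloxy)-6-methyl-2-oxo-2H-pyran-5-carboxylate | Cc1oc(=O)cc(OCc2ccccc2)c1C(=O)Oc1cc(C)c(C(=O)OCc2ccccc2)c(O)c1
A7 | alternative 3 | 1,1-bis(trimethylsilyloxy)ethene | C=C(O[Si](C)(C)C)O[Si](C)(C)C
A8 | alternative 3 | benzyl 4-{[2-(benzyloxy)-4-hydroxy-6-methylbenzoyl]oxy}-2-hydroxy-6-methylbenzoate | Cc1cc(O)cc(OCc2ccccc2)c1C(=O)Oc1cc(C)c(C(=O)OCc2ccccc2)c(O)c1
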